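**Retrosynthetic overview**
- Feature: in the 2,3-dihydroxybenzoate head the carboxyl carbon sits on the benzene carbon directly beside one of the two catechol oxygens, and the ester oxygen is bonded to the unbranched primary C1 of the C21 chain. The first fact invites oxygen-directed lithiation of a catechol ketal, the second an SN2 alkylation of a carboxylate.
- Key disconnection: the aryl C–CO2 bond and the ester O–C1 bond are cut together, leading to catechol acetonide, CO2 and (S)-1-iodo-18-methylicosane, which are reunited in one flask.
- Chain disconnection: the C16–C17 bond, leading to 16-bromohexadecan-1-ol and the Grignard reagent of (S)-1-bromo-2-methylbutane, which delivers the only stereocentre (C18) ready-made.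
- Rings: the benzene ring is bought as catechol. The only ring formed is the temporary five-membered dioxole (step 1), which is opened again in the last step.

Key step: step 4

Remark: the configuration at C18 is carried unchanged from commercial (S)-1-bromo-2-methylbutane, so the enantiomeric purity of the target is assumed to equal that of this reagent.

**Route**

Step 1
Reactants: 1 catechol
Product: 2 2,2-dimethyl-1,3-benzodioxole
Conditions: 2,2-dimethoxypropane, p-toluenesulfonic acid monohydrate (p-TsOH·H2O, cat.), toluene, reflux, MeOH removed (4 Å molecular sieves in a Soxhlet)
Reagents that add atoms: 2,2-dimethoxypropane, COC(C)(C)OC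
Why: Acid-catalysed transketalisation in which the two adjacent phenolic oxygens replace both methoxy groups and close the five-membered dioxole, driven by removal of methanol.

Step 2
Reactants: 3 (S)-1-bromo-2-methylbutane, 4 16-bromohexadecan-1-ol
Product: 6 (S)-18-methylicosan-1-ol, via (S)-2-methylbutylmagnesium bromide 5 (not isolated)
Conditions: 3, Mg, THF, 45 °C, giving 5 (3 equiv); then 4, Li2CuCl4 (5 mol %), THF, −20 °C → rt; aq. NH4Cl
Reagents that add atoms: none
Why: Copper-catalysed alkyl–alkyl Grignard cross-coupling (Kochi coupling) in which the first equivalent of 5 is spent on the hydroxyl proton and the rest displaces the primary bromide at C16, while the stereocentre, one carbon away from the C–Mg bond and without an acidic hydrogen, should keep its (S) configuration.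

Step 3
Reactants: 6 (S)-18-methylicosan-1-ol
Product: 7 (S)-1-iodo-18-methylicosane
Conditions: I2, PPh3, imidazole, CH2Cl2, 0 °C → rt
Reagents that add atoms: iodine, II
Why: Appel-type iodination in which the primary alcohol is activated as an alkoxyphosphonium ion and displaced by iodide in an SN2 step far from the stereocentre.

Step 4
Reactants: 2 2,2-dimethyl-1,3-benzodioxole, 8 carbon dioxide, 7 (S)-1-iodo-18-methylicosane
Product: 11 (S)-18-methylicosyl 2,2-dimethyl-1,3-benzodioxole-4-carboxylate, via 4-lithio-2,2-dimethyl-1,3-benzodioxole 9 (not isolated), via lithium 2,2-dimethyl-1,3-benzodioxole-4-carboxylate 10 (not isolated)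
Conditions: 2 (2.2 equiv), n-BuLi (2.0 equiv, hexanes), THF, 0 °C, 2 h; CO2 gas (dried, excess), −78 °C → rt, then Ar purge; DMF, 7 (1.0 equiv), 65 °C; aq. NH4Cl
Reagents that add atoms: none
Why: The two dioxole oxygens coordinate n-BuLi and acidify the flanking ring C–H bonds, and because C4 and C7 of 2 are equivalent by symmetry the directed ortho-lithiation should give the single aryllithium 9. 9 adds to CO2 to form the aryl–carboxyl C–C bond as lithium carboxylate 10, and once DMF is added and the mixture is warmed the carboxylate oxygen displaces iodide from the unhindered primary C1 of 7 by SN2, which forms the O–C1 ester bond. The closest known reaction types are the carboxylation of ortho-lithiated 1,3-benzodioxoles and the O-alkylation of carboxylate salts by primary iodides in dipolar aprotic solvent, run here one after the other without isolation. No ring is closed and no stereocentre is formed; the (S) centre at C18 lies seventeen carbons from the reacting carbon and is not touched. The step needs regioselective metalation, secured by the ring oxygens and the symmetry of 2, and alkylation at the carboxylate oxygen only, secured by the ketal that masks both phenols. Keeping 2 in excess over n-BuLi leaves no butyllithium to be carboxylated, so no pentanoate competes for 7, and no acyl activation is required.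

Step 5
Reactants: 11 (S)-18-methylicosyl 2,2-dimethyl-1,3-benzodioxole-4-carboxylate
Product: 12 gentiside H, (S)-18-methylicosyl 2,3-dihydroxybenzoate
Conditions: CF3CO2H/H2O (9:1), CH2Cl2, 0 °C → rt, under Ar
Reagents that add atoms: none
Why: Acid-catalysed ketal hydrolysis in which protonation of a dioxole oxygen, ring opening to the oxocarbenium ion and capture by water should release acetone and the free catechol, while the primary alkyl benzoate and the saturated chain are inert to aqueous CF3CO2H at room temperature.

**Compound list**
1 | catechol | Oc1ccccc1O | starting material
2 | 2,2-dimethyl-1,3-benzodioxole | CC1(C)Oc2ccccc2O1 | intermediate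
3 | (S)-1-bromo-2-methylbutane | CC[C@H](C)CBr | starting material
4 | 16-bromohexadecan-1-ol | OCCCCCCCCCCCCCCCCBr | starting material
5 | (S)-2-methylbutylmagnesium bromide | CC[C@H](C)C[Mg]Br | intermediate
6 | (S)-18-methylicosan-1-ol | CC[C@H](C)CCCCCCCCCCCCCCCCCO | intermediate
7 | (S)-1-iodo-18-methylicosane | CC[C@H](C)CCCCCCCCCCCCCCCCCI | intermediate
8 | carbon dioxide | O=C=O | starting material
9 | 4-lithio-2,2-dimethyl-1,3-benzodioxole | CC1(C)Oc2cccc([Li])c2O1 | intermediate
10 | lithium 2,2-dimethyl-1,3-benzodioxole-4-carboxylate | CC1(C)Oc2cccc(C(=O)[O-])c2O1.[Li+] | intermediate
11 | (S)-18-methylicosyl 2,2-dimethyl-1,3-benzodioxole-4-carboxylate | CC[C@H](C)CCCCCCCCCCCCCCCCCOC(=O)c1cccc2OC(C)(C)Oc12 | intermediate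
12 | gentiside H, (S)-18-methylicosyl 2,3-dihydroxybenzoate | CC[C@H](C)CCCCCCCCCCCCCCCCCOC(=O)c1cccc(O)c1O | target

**Step count**
Total: 5 steps. Longest linear sequence: 4 steps (steps 2, 3, 4 and 5, from 3 and 4 to 12).

**Steps most likely to fail, with fallbacks**

Step 4. The lithium carboxylate may be too tightly ion-paired to alkylate at a useful rate. In addition, part of the aryllithium may add to carboxylate already formed during the CO2 quench and give a diaryl ketone. Either process would leave iodide 7 unconsumed. The fallback sets out from 2 and comes back at 11. Compound 2 is lithiated and carboxylated as above (through 9 and 10), but the mixture is acidified cold with dilute HCl and 2,2-dimethyl-1,3-benzodioxole-4-carboxylic acid F1 is isolated. F1 is then joined to alcohol 6, not to iodide 7, by Steglich esterification (N,N'-dicyclohexylcarbodiimide, 4-(dimethylamino)pyridine cat., CH2Cl2, 0 °C → rt). The ester C–O bond is thus made by acyl transfer instead of SN2, and the product is 11.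

Step 2. The magnesium alkoxide formed from the bromo alcohol may precipitate and couple slowly. Homocoupling of the Grignard reagent and reduction or elimination of the bromide would then compete and give material that is hard to separate from 6. The fallback sets out from 4 and comes back at 6. The hydroxyl group of 4 is masked with 3,4-dihydro-2H-pyran (pyridinium p-toluenesulfonate cat., CH2Cl2) to give 2-[(16-bromohexadecyl)oxy]oxane F2. F2 is coupled with 5 (about 1.5 equiv) under Li2CuCl4 catalysis in THF to give 2-{[(18S)-18-methylicosyl]oxy}oxane F3, a mixture of two epimers at the acetal carbon. Methanolysis (p-TsOH·H2O cat., MeOH, rt) should then return 6.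

Step 5. Ketal hydrolysis may be slow because the ester-bearing ring disfavours the oxocarbenium ion and the waxy ester dissolves poorly in aqueous acid. Forcing the acid risks ester cleavage and air oxidation of the freed catechol. The fallback sets out from 7 and comes back at 12, and avoids the ketal altogether. Commercial 2,3-dihydroxybenzoic acid (O=C(O)c1cccc(O)c1O) is converted into its potassium carboxylate with KHCO3 in DMF and alkylated with 7 at 50–60 °C. Bicarbonate is too weak a base to deprotonate the phenols, so only the carboxylate oxygen should be alkylated, giving 12 directly.

**Further compounds**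
F1 | step 4 | 2,2-dimethyl-1,3-benzodioxole-4-carboxylic acid | CC1(C)Oc2cccc(C(=O)O)c2O1
F2 | step 2 | 2-[(16-bromohexadecyl)oxy]oxane | BrCCCCCCCCCCCCCCCCOC1CCCCO1
F3 | step 2 | 2-{[(18S)-18-methylicosyl]oxy}oxane | CC[C@H](C)CCCCCCCCCCCCCCCCCOC1CCCCO1
F0 | step 5 | none | none
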